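**Retrosynthetic overview**
- Target ⇒ its 2'-O-benzyl ether, with hydrogenolysis last. Rings A and B are bought, and ring C is the only ring made.
- Ring C is cut at O1–C8a and the 6-OH is removed in the same disconnection. Both C–O bonds come from one oxidation of an open-chain 1,3-diketone whose ring A is a plain 2-hydroxy-4,5-dimethoxyphenyl group (phenol → ortho-quinone → enol-O conjugate addition at the free C–H → 5,6-catechol).
- The 1,3-diketone ⇒ crossed Claisen condensation of the ring B methyl ketone with a ring A phenyl salicylate.
- The ring B ketone ⇒ O-benzylation of 2'-hydroxy-6'-methoxyacetophenone.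

Assumption: the target has no stereocentre and the C2–C1' bond rotates freely, so it is one achiral compound and no step needs stereocontrol.

**Step 1**
Reactants: 1 2'-hydroxy-6'-methoxyacetophenone
Product: 2 2'-(benzyloxy)-6'-methoxyacetophenone
Conditions: BnBr (1.2 equiv), K2CO3 (2 equiv), DMF, 60 °C
Reagents that add atoms: benzyl bromide, BrCc1ccccc1
Why: Williamson ether synthesis, in which K2CO3 deprotonates the chelated phenol and the phenoxide displaces bromide (SN2); the benzyl ether keeps ring B inert to the later phenol oxidant, and no stereocentre is formed.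

**Step 2**
Reactants: 2 2'-(benzyloxy)-6'-methoxyacetophenone; 3 phenyl 2-hydroxy-4,5-dimethoxybenzoate (bulk intermediate of the drug acotiamide)
Product: 4 1-[2-(benzyloxy)-6-methoxyphenyl]-3-(2-hydroxy-4,5-dimethoxyphenyl)propane-1,3-dione (mostly enol)
Conditions: LiN(SiMe3)2 (3.3 equiv), THF, −78 °C to rt; then 1 M HCl, 0 °C
Reagents that add atoms: none
Why: Crossed Claisen condensation, in which ketone 2 is enolised and C-acylated by the lithiated, non-enolisable salicylate 3; the phenoxide leaving group offsets the deactivating ortho-phenoxide, deprotonation of the 1,3-diketone drives the reaction, and the cold mild quench avoids cyclodehydration.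

**Step 3**
Reactants: 4 1-[2-(benzyloxy)-6-methoxyphenyl]-3-(2-hydroxy-4,5-dimethoxyphenyl)propane-1,3-dione
Product: 7 2'-(benzyloxy)-5,6-dihydroxy-7,8,6'-trimethoxyflavone, via acyl-ortho-quinone 5 (not isolated), via flavone-5,6-quinone 6 (not isolated)
Conditions: IBX (2.2 equiv), DMF, 0 °C to rt, dark; then aq. Na2S2O4, EtOAc, rt
Reagents that add atoms: 2-iodoxybenzoic acid (IBX), OI1(=O)OC(=O)c2ccccc12
Why: Proposed new method: a phenol ortho-oxygenation/oxa-Michael/re-aromatisation cascade that closes ring C at an unfunctionalised C–H; IBX (pentavalent iodine) binds the ring A phenol and delivers oxygen to its only free ortho carbon, giving acyl-ortho-quinone 5, whose remaining C–H carbon is the β-position of both the quinone C=O and the side-chain C=O; the diketone enol oxygen reaches only this carbon through a six-membered transition state (6-endo oxa-Michael addition, equally an oxa-6π closure of the 1-oxatriene tautomer, whereas C-attack would need a four-membered ring), and loss of the C8a proton restores the arene as the 5,6-catechol, so the old phenol becomes 5-OH, the IBX oxygen becomes 6-OH and the enol oxygen becomes O1; surplus IBX takes the catechol on to quinone 6 and Na2S2O4 returns it to 7; the closest known reaction types are the IBX oxidation of electron-rich phenols to ortho-quinones with reductive work-up to catechols, and the conjugate addition of heteroatom or 1,3-dicarbonyl nucleophiles to ortho-quinones (cyclodopa-type closure, oxidative catechol/1,3-dicarbonyl benzofuran annulation), neither of which has been used to form a chromone O1–C8a bond; no stereocentre is formed.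

**Step 4**
Reactants: 7 2'-(benzyloxy)-5,6-dihydroxy-7,8,6'-trimethoxyflavone
Product: 8 5,6,2'-trihydroxy-7,8,6'-trimethoxyflavone
Conditions: H2 (1 atm), 10% Pd/C, EtOAc/MeOH, rt
Reagents that add atoms: none
Why: Catalytic hydrogenolysis of the benzyl aryl ether; at 1 atm and rt the chromone C2=C3 bond, the methyl ethers and the catechol are untouched, and the reducing medium protects the catechol from air oxidation.

**Compound list**
1 | 2'-hydroxy-6'-methoxyacetophenone | CC(=O)c1c(O)cccc1OC | starting material
2 | 2'-(benzyloxy)-6'-methoxyacetophenone | CC(=O)c1c(OCc2ccccc2)cccc1OC | intermediate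
3 | phenyl 2-hydroxy-4,5-dimethoxybenzoate | COc1cc(O)c(cc1OC)C(=O)Oc1ccccc1 | starting material
4 | 1-[2-(benzyloxy)-6-methoxyphenyl]-3-(2-hydroxy-4,5-dimethoxyphenyl)propane-1,3-dione | COc1cc(O)c(cc1OC)C(=O)CC(=O)c1c(OC)cccc1OCc1ccccc1 | intermediate
5 | 1-[2-(benzyloxy)-6-methoxyphenyl]-3-(3,4-dimethoxy-5,6-dioxocyclohexa-1,3-dien-1-yl)propane-1,3-dione (acyl-ortho-quinone, not isolated) | COC1=C(OC)C(=O)C(=O)C(=C1)C(=O)CC(=O)c1c(OC)cccc1OCc1ccccc1 | intermediate
6 | 2-[2-(benzyloxy)-6-methoxyphenyl]-7,8-dimethoxy-4H-chromene-4,5,6-trione (flavone-5,6-quinone, not isolated) | COC1=C(OC)C(=O)C(=O)C2=C1OC(=CC2=O)c1c(OC)cccc1OCc1ccccc1 | intermediate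
7 | 2'-(benzyloxy)-5,6-dihydroxy-7,8,6'-trimethoxyflavone | COc1cccc(OCc2ccccc2)c1-c1cc(=O)c2c(O)c(O)c(OC)c(OC)c2o1 | intermediate
8 | 5,6,2'-trihydroxy-7,8,6'-trimethoxyflavone | COc1cccc(O)c1-c1cc(=O)c2c(O)c(O)c(OC)c(OC)c2o1 | target

**Total step count:** 4. **Longest linear sequence:** 4 (1 → 2 → 4 → 7 → 8).

**Steps most likely to fail**

**Step 3 (the new step).**
- The chelated, acyl-bearing phenol may react slowly with IBX.
- It may be oxidised at the para position, losing the future 8-OMe as a para-quinone.
- IBX may hydroxylate the central carbon of the diketone.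
- Compound 4 may cyclodehydrate to the 6,7-dimethoxyflavone.

The fallback uses known chemistry only, sets out from 2 and comes back at 8.
- Ketone 2 is enolised with LiN(SiMe3)2 in THF and acylated with commercial methyl 2-bromo-3,4,5-trimethoxybenzoate. This gives 1-[2-(benzyloxy)-6-methoxyphenyl]-3-(2-bromo-3,4,5-trimethoxyphenyl)propane-1,3-dione F2.
- Intramolecular Ullmann-type O-arylation (CuI, K2CO3, DMF, 110 °C) closes ring C to 2'-(benzyloxy)-6,7,8,6'-tetramethoxyflavone F3.
- Ketone-directed C5–H hydroxylation ([RuCl2(p-cymene)]2, PhI(OCOCF3)2, CF3CO2H/(CF3CO)2O, then aqueous work-up) gives 2'-(benzyloxy)-5-hydroxy-6,7,8,6'-tetramethoxyflavone F4.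
- BCl3 (excess, CH2Cl2, −78 °C to rt) removes the benzyl group. By chelation relayed from the 5-O–boron complex it also removes only the 6-O-methyl group, giving 8.

**Step 2.** The lithiated, electron-rich salicylate 3 may be too poor an electrophile, leading to recovered ketone or self-condensation. The fallback sets out from 2 and comes back at 4.
- Commercial 2-hydroxy-4,5-dimethoxybenzoic acid is condensed with acetone ((CF3CO)2O, CF3CO2H, rt) to 6,7-dimethoxy-2,2-dimethyl-4H-1,3-benzodioxin-4-one F1. This is a neutral acylal that masks the phenol and activates the carboxyl group at the same time.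
- Enolised 2 (LiN(SiMe3)2, 2.2 equiv, THF, −78 to 0 °C) opens F1 at the carbonyl. The hemiketal alkoxide collapses to release the phenoxide, and a mild acid quench gives 4.

**Step 4.** Risks are over-reduction of the C2=C3 bond and catalyst poisoning by iodine-containing residues from step 3. The fallback sets out from 7 and comes back at 8.
- It replaces reduction by Lewis-acid ether cleavage: BCl3 (3 equiv) with pentamethylbenzene (5 equiv) in CH2Cl2 at −78 °C.
- BCl3 ionises the benzyl ether and the arene captures the benzyl cation by Friedel–Crafts alkylation.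
- The low temperature spares the methyl ethers. This fallback makes no new route compound.

**Further compounds**
F1 | step 2 | 6,7-dimethoxy-2,2-dimethyl-4H-1,3-benzodioxin-4-one | COc1cc2OC(C)(C)OC(=O)c2cc1OC
F2 | step 3 | 1-[2-(benzyloxy)-6-methoxyphenyl]-3-(2-bromo-3,4,5-trimethoxyphenyl)propane-1,3-dione | COc1cc(C(=O)CC(=O)c2c(OC)cccc2OCc2ccccc2)c(Br)c(OC)c1OC
F3 | step 3 | 2'-(benzyloxy)-6,7,8,6'-tetramethoxyflavone | COc1cccc(OCc2ccccc2)c1-c1cc(=O)c2cc(OC)c(OC)c(OC)c2o1
F4 | step 3 | 2'-(benzyloxy)-5-hydroxy-6,7,8,6'-tetramethoxyflavone | COc1cccc(OCc2ccccc2)c1-c1cc(=O)c2c(O)c(OC)c(OC)c(OC)c2o1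
F0 | step 4 | none | none
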